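Readings and results come from a simulation for substances that don't exist.

- 3 questions stand on this flask, and each is an entry in one account: how much of the reagent has gone to which hand.

| setting | maple | larch | alder | flask |
|---|---|---|---|---|
| left-handed substrate | 11 mM | 11 mM | 11 mM | 11 mM |
| right-handed substrate | 11 mM | 11 mM | 11 mM | 11 mM |
| reagent | 12.1 mM | 12.1 mM | 12.1 mM | 12.1 mM |
| free catalyst | 37 µM | 82 µM | 55 µM | 55 µM |
| added ligand | 90 µM | 90 µM | 90 µM | 90 µM |
| impurity | 5.8 µM | 5.8 µM | 12 µM | 5.8 µM |
| remark | run made earlier | run made earlier | run made earlier |  |
| time |  |  |  | 1.0 h |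

| run | time / min | left-handed product / % | right-handed product / % | left-handed substrate / % |
|---|---|---|---|---|
| maple | 10.0 | 4.6 | 3.6 | 45.6 |
| maple | 20.0 | 8.1 | 7.8 | 43.6 |
| maple | 25.0 | 11.2 | 7.7 | 39.6 |
| maple | 40.0 | 12.8 | 10.5 | 35.6 |
| larch | 3.00 | 4.9 | 4.3 | 46.6 |
| larch | 6.00 | 8.0 | 5.2 | 42.3 |
| larch | 15.0 | 13.0 | 11.2 | 33.7 |
| larch | 40.0 | 27.2 | 17.5 | 24.2 |
| alder | 5.00 | 4.4 | 1.6 | 48.3 |
| alder | 12.0 | 8.2 | 5.0 | 41.8 |
| alder | 25.0 | 14.4 | 10.8 | 36.4 |
| alder | 40.0 | 17.1 | 14.8 | 31.4 |

(readings scatter by 1 percentage point)

- free catalyst is single-handed; left-handed substrate and right-handed substrate are mirror images of each other, charged as a racemate, each of them at the stated concentration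
- the numbers in the tables scatter with a standard deviation of 1 percentage point
- an excess is the difference of the two amounts in percent of their sum
- an excess is below zero if the other one leads

1. excess of left-handed product over right-handed product in the product at 3.0 min
2. excess of left-handed product over right-handed product in the product at 1.0 h
3. part of the left-handed substrate and right-handed substrate charged together that has reacted at 1.0 h

- The account opens with the reagent. Counting one reagent for each product formed, as we assume here, the reagent ceiling, the part of the racemate charged that the reagent charge can pay for, is 55.0%. The reagent is the limiting reagent, its charge being less than the racemate's.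
- The zero of our scale is the even split: 27.5% of the racemate to each product at the ceiling. Any excess is a departure from it.
- By the readings, the larch run has spent the most of the 3 runs at 40.0 min: 49.5% of its reagent as left-handed product, 31.8% as right-handed product, and 18.7% unspent. Those entries read as an excess of 21.7%, with a scatter of 1 percentage point on each reading.
- The alder run, with this flask's catalyst charge but 12 µM of impurity against 5.8 µM, has spent 58.0% by the same time.
- Our own estimate for this flask at 1.0 h: reagent still unspent, and an excess near the larch reading, which is the reading furthest along the account.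
- The forecast gives 12% at 3.0 min, 14% at 1.0 h and 41% reacted, saying “Selectivity is weak and noisy”. Against the ceiling, its reacted part leaves 25.5% of the reagent unspent. Its late excess stands below our larch reading, and there we differ.

- The flask gives 7.09% at 3.0 min, 20.3% at 1.0 h and 40.4% reacted, so the late excess lies 6.3 points above the forecast.

    free catalyst + left-handed substrate ⇌ catalyst intermediate A (K = 2670 M⁻¹, k = 7320 M⁻¹ min⁻¹)
    free catalyst + right-handed substrate ⇌ catalyst intermediate B (K = 1100 M⁻¹, k = 99900 M⁻¹ min⁻¹)
    reagent + catalyst intermediate A → free catalyst + left-handed product (k = 1130 M⁻¹ min⁻¹)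
    reagent + catalyst intermediate B → free catalyst + right-handed product (k = 427 M⁻¹ min⁻¹)
    2 free catalyst → spent catalyst A (k = 370 M⁻¹ min⁻¹)
    free catalyst + added ligand ⇌ idle complex (K = 3.40 × 10⁵ M⁻¹, k = 3410 M⁻¹ min⁻¹)
    free catalyst + impurity → spent catalyst B (k = 1.88 × 10⁵ M⁻¹ min⁻¹)

- At 0.307 h the reagent in this flask was going to left-handed product 1.5 times as fast as to right-handed product. Against the ceiling, the reacted part leaves 26.5% of this flask's reagent unspent at 1.0 h. The neighbour charged with 48 mM of reagent has a ceiling of 218%, its charge being more than the racemate's. There 91.8% reacted, which leaves 57.9% of its reagent unspent.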